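At the first reading of the alpha run, 0.625 d, the substrate stands at 2% and the intermediate at 1%, beside 33% of other capture product and 68% of target.

| flask | substrate | first nucleophile | solid second nucleophile | remark | time |
|---|---|---|---|---|---|
| gamma | 0.50 M | 1.1 equiv | 0.60 equiv | run made earlier |  |
| alpha | 0.50 M | 4.4 equiv | 0.60 equiv | run made earlier |  |
| Sunday's | 0.50 M | 0.950 equiv | 0.600 equiv |  | 15 d |
| Friday's | 0.50 M | 2.80 equiv | 0.600 equiv |  | 15 d |

| run | time / d | other capture product / % | substrate / % | intermediate / % | target / % |
|---|---|---|---|---|---|
| gamma | 1.67 | 53 | 0 | 0 | 46 |
| gamma | 3.00 | 55 | 0 | 0 | 44 |
| gamma | 5.00 | 51 | 0 | 2 | 49 |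
| gamma | 6.00 | 52 | 0 | 1 | 46 |
| gamma | 8.00 | 53 | 0 | 0 | 46 |
| alpha | 0.625 | 33 | 2 | 1 | 68 |
| alpha | 2.08 | 33 | 0 | 2 | 69 |
| alpha | 4.00 | 33 | 1 | 1 | 68 |
| alpha | 5.00 | 29 | 1 | 2 | 72 |
| alpha | 8.00 | 33 | 0 | 1 | 70 |

(readings scatter by 2 percentage points)

* which of these there is most of at the end, counted by the substrate in it, Sunday's (intermediate / substrate / other capture product / target)
* which of these there is most of at the end, counted by the substrate in it, Friday's (intermediate / substrate / other capture product / target)
* how much there is at the end of the one of these that leads, in percent of the substrate charged: Sunday's
* how much there is at the end of the one of these that leads, in percent of the substrate charged: Friday's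

- solid, in amounts per volume of the solution: solid second nucleophile
- steps under discussion: second nucleophile + intermediate -> other capture product; second nucleophile -> decomposed reagent; solid second nucleophile <-> second nucleophile; 2 second nucleophile -> homo dimer; first nucleophile + intermediate -> target; substrate -> intermediate
- at the start none of the solid second nucleophile is in solution

First, does the time asked matter? Other capture product in the alpha run reads 33% at the first reading and 33% at 8.00 d. We therefore take the last readings as end values, although 15 d lies further out.

Second, where did the substrate go? At the last readings the two products sum to 99.0% in the gamma run and 103% in the alpha run. We can therefore treat them as sharing the whole charge, and one ratio gives both amounts.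

Third, how does that ratio move? Both captures take the same intermediate, so at each moment the rate of making target over that of making other capture product, a selectivity factor, goes with c(first nucleophile)/c(second nucleophile). Target over other capture product at the last readings reads 0.868 in the gamma run and 2.12 in the alpha run, for 4.00 times the first nucleophile. The logarithm of the one change over the logarithm of the other gives the charge order of the ratio, 0.645, a reading of less than 1.

Carried from the gamma run, this gives a ratio of 0.790 for Sunday's, so other capture product leads at 55.9%. For Friday's it gives 1.59, so target leads at 61.3%.

The forecast says other capture product at 55% (51% to 59%) and target at 61% (56% to 66%), from an “apparent order near 0.6 on average concentration”, and our Sunday's figure stands 0.90 percentage points above it.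

The flask gives 55.2% of other capture product on Sunday's and 61.3% of target on Friday's, a Sunday's ratio of 0.812 against our 0.790.

second nucleophile + intermediate → other capture product (k = 0.00740 /M/s); second nucleophile → decomposed reagent (k = 1.10 × 10⁻⁵ /s); solid second nucleophile ⇌ second nucleophile, rate k3*(cs3 - [second nucleophile]) while solid is left; crystals form when [second nucleophile] > cs3 (solubility = 0.260 M, k = 4.40 × 10⁻⁵ /s); 2 second nucleophile → homo dimer (k = 2.00 × 10⁻⁵ /M/s); first nucleophile + intermediate → target (k = 3.60 × 10⁻⁴ /M/s); substrate → intermediate (k = 8.10 × 10⁻⁵ /s) At 150 d Sunday's still holds 55.2% of other capture product. With 0.700 equiv of first nucleophile, one more flask like Friday's gets a ratio of 0.649 from our order, hence 60.7% of other capture product, which is more than the 0.600 equiv of solid second nucleophile charged; that flask holds 57.9% of other capture product.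

(The data were generated by integration for substances that don't exist.)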